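The retrosynthesis first cuts both CH=CMe2 double bonds at once, with the phenols masked as acetates, giving a 3,8-diallylflavone and 2-methyl-2-butene. It then cuts O1–C2, the C3–CH2 bond of the 3-allyl group, C2–C3, and the C8–CH2 bond of the 8-allyl group.
Enabling feature: the chains on C3 (ring C) and C8 (ring A) are the same ArCH2–CH=CMe2 unit, each beside a phenol oxygen (O2', O7) that adds to it under acid. A terminal CH2–CH=CH2 on the same carbons withstands heat, p-TsOH and BCl3.
Forward: ring A (2,4,6-trihydroxyacetophenone) takes up its allyl group first, by O-allylation and Claisen shift next to the only free phenol, so this oxygen must become O1 and the allylated carbon C8.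
Ring B (2,4-dihydroxybenzoic acid) is joined as an aryl ester and moved to carbon (Baker–Venkataraman). The diketone is then C-allylated, and ring C closes last by cyclodehydration.
Benzyl ethers are exchanged for acetates on the diallylflavone, the twofold cross-metathesis follows, and methanolysis frees the phenols without acid.
Stereochemistry: the target has no stereocentre and its alkenes have no E/Z isomers. The one centre met on the way (C2 of the allylated diketone) is racemic and disappears on ring closure.

Key step: step 11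

Remark: flavone numbering is used (ring C: O1, C2, C3, C4; ring A: C5–C8; ring B: primed positions). Reagents whose atoms do not reach the target (benzyl bromide, acetic anhydride) carry no compound number.

Step 1
Reactants: 1 2,4,6-trihydroxyacetophenone
Product: 2 1-[2,4-bis(benzyloxy)-6-hydroxyphenyl]ethanone
Conditions: BnBr (2.1 equiv), K2CO3 (2.2 equiv), DMF, rt → 50 °C
Reagents that add atoms: benzyl bromide, BrCc1ccccc1
Why: Williamson etherification; the 4-OH and one of the two equivalent ortho OH groups are alkylated, while the last ortho OH is hydrogen-bonded to the acetyl carbonyl and should stay free when only two equivalents of halide are offered.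

Step 2
Reactants: 2 1-[2,4-bis(benzyloxy)-6-hydroxyphenyl]ethanone; 3 allyl bromide
Product: 4 1-[2-(allyloxy)-4,6-bis(benzyloxy)phenyl]ethanone
Conditions: K2CO3, DMF, 60 °C
Reagents that add atoms: allyl bromide (3), C=CCBr
Why: Williamson etherification; warming in a dipolar aprotic solvent with a reactive allylic halide overcomes the chelation of the remaining phenol, and no other nucleophilic site is left.

Step 3
Reactants: 4 1-[2-(allyloxy)-4,6-bis(benzyloxy)phenyl]ethanone
Product: 5 1-[3-allyl-4,6-bis(benzyloxy)-2-hydroxyphenyl]ethanone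
Conditions: PhNEt2, 200 °C, argon, sealed tube
Reagents that add atoms: none
Why: Aromatic Claisen rearrangement; only C3 of the two ortho carbons bears a hydrogen (the other carries the acetyl group), so the [3,3] shift followed by enolisation should place the allyl group next to the phenol that later becomes O1, fixing it as C8 of the flavone.

Step 4
Reactants: 6 2,4-dihydroxybenzoic acid
Product: 8 2,4-bis(benzyloxy)benzoic acid, via benzyl 2,4-bis(benzyloxy)benzoate 7 (not isolated)
Conditions: BnBr (3.3 equiv), K2CO3, DMF, 60 °C; then KOH, MeOH/THF/H2O, 65 °C; 1 M HCl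
Reagents that add atoms: benzyl bromide, BrCc1ccccc1; potassium hydroxide, [K+].[OH-]
Why: Exhaustive Williamson benzylation followed by saponification; hydroxide cleaves only the benzyl ester by acyl–oxygen fission and leaves the two aryl benzyl ethers untouched.

Step 5
Reactants: 5 1-[3-allyl-4,6-bis(benzyloxy)-2-hydroxyphenyl]ethanone; 8 2,4-bis(benzyloxy)benzoic acid
Product: 9 2-acetyl-6-allyl-3,5-bis(benzyloxy)phenyl 2,4-bis(benzyloxy)benzoate
Conditions: EDCI, DMAP (0.3 equiv), CH2Cl2, 0 °C → rt
Reagents that add atoms: none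
Why: Steglich esterification; the carbodiimide activates 8, and the acylpyridinium ion formed with DMAP acylates the chelated, flanked phenol of 5, which is the only nucleophile present.

Step 6
Reactants: 9 2-acetyl-6-allyl-3,5-bis(benzyloxy)phenyl 2,4-bis(benzyloxy)benzoate
Product: 10 1-[3-allyl-4,6-bis(benzyloxy)-2-hydroxyphenyl]-3-[2,4-bis(benzyloxy)phenyl]propane-1,3-dione
Conditions: LiN(SiMe3)2 (3 equiv), THF, −78 °C → rt; 1 M HCl
Reagents that add atoms: none
Why: Baker–Venkataraman rearrangement; the methyl ketone enolate attacks the neighbouring aryl ester through a six-membered transition state, the O→C acyl shift is driven by formation of the diketonate and phenoxide, and the amide base neither hydrolyses the ester nor moves the allyl double bond.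

Step 7
Reactants: 10 1-[3-allyl-4,6-bis(benzyloxy)-2-hydroxyphenyl]-3-[2,4-bis(benzyloxy)phenyl]propane-1,3-dione; 3 allyl bromide
Product: 11 (±)-2-allyl-1-[3-allyl-4,6-bis(benzyloxy)-2-hydroxyphenyl]-3-[2,4-bis(benzyloxy)phenyl]propane-1,3-dione
Conditions: allyl bromide (1.1 equiv), K2CO3 (1.5 equiv), acetone, reflux
Reagents that add atoms: allyl bromide (3), C=CCBr
Why: SN2 C-alkylation of a 1,3-diketone enolate, as known for o-hydroxydibenzoylmethanes; the soft central carbon should outrun the phenol, which is chelated and flanked by allyl and acyl groups, and the new centre is racemic and is erased in step 8.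

Step 8
Reactants: 11 (±)-2-allyl-1-[3-allyl-4,6-bis(benzyloxy)-2-hydroxyphenyl]-3-[2,4-bis(benzyloxy)phenyl]propane-1,3-dione
Product: 12 3,8-diallyl-5,7-bis(benzyloxy)-2-[2,4-bis(benzyloxy)phenyl]-4H-chromen-4-one
Conditions: p-TsOH·H2O (0.2 equiv), toluene, 110 °C, Dean–Stark
Reagents that add atoms: none
Why: Acid-catalysed cyclodehydration, the closing stage of the Baker–Venkataraman flavone synthesis; the single free phenol adds to the ring B carbonyl and water is lost, and since the benzyl ethers on O5 and O2' hold under catalytic sulfonic acid, no other phenol can close and the 8-allyl regiochemistry is kept.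

Step 9
Reactants: 12 3,8-diallyl-5,7-bis(benzyloxy)-2-[2,4-bis(benzyloxy)phenyl]-4H-chromen-4-one
Product: 13 3,8-diallyl-5,7,2',4'-tetrahydroxyflavone
Conditions: BCl3 (10 equiv), C6HMe5 (15 equiv), CH2Cl2, −78 °C; MeOH quench at −78 °C, aqueous work-up
Reagents that add atoms: none
Why: Lewis acid cleavage of aryl benzyl ethers with a cation scavenger; BCl3 binds each ether oxygen, the benzyl cation is taken up by non-basic pentamethylbenzene (Friedel–Crafts capture) instead of the electron-rich C6 of ring A, and at −78 °C the monosubstituted allyl alkenes are neither protonated nor attacked.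

Step 10
Reactants: 13 3,8-diallyl-5,7,2',4'-tetrahydroxyflavone
Product: 14 3,8-diallyl-5,7,2',4'-tetraacetoxyflavone
Conditions: Ac2O, pyridine, DMAP (cat.), rt
Reagents that add atoms: acetic anhydride, CC(=O)OC(C)=O
Why: DMAP-catalysed peracetylation; nucleophilic catalysis also brings in the chelated 5-OH, so all four phenols carry groups that later leave without acid.

Step 11
Reactants: 14 3,8-diallyl-5,7,2',4'-tetraacetoxyflavone; 15 2-methyl-2-butene
Product: 16 3,8-diprenyl-5,7,2',4'-tetraacetoxyflavone
Conditions: second-generation Grubbs catalyst (H2IMes)(PCy3)Cl2Ru(=CHPh) (2 × 5 mol %), 1,4-benzoquinone (10 mol %), CH2Cl2/2-methyl-2-butene 1:1 (large excess), 40 °C, pressure tube, argon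
Reagents that add atoms: 2-methyl-2-butene (15), CC=C(C)C
Why: Olefin cross-metathesis by the Chauvin mechanism: the 14-electron ruthenium alkylidene formed by loss of PCy3 adds [2+2] to each unhindered terminal CH=CH2, cycloreversion gives the chain-bound alkylidene Ru=CH–CH2Ar, and a second [2+2]/cycloreversion with 2-methyl-2-butene delivers the CH=CMe2 terminus, while the methylidene and ethylidene fragments leave together as propene. The closest known reaction is the conversion of allylarenes into prenylarenes with 2-methyl-2-butene and this catalyst. No ring closes, because C3 and C8 lie on opposite edges of the planar chromenone and a link between the two chains would be a strained bridged nine-membered ring; no stereocentre forms and the gem-dimethyl terminus has no E/Z isomers. The step needs cross- over self-metathesis at both chains: the solvent-level excess of the trisubstituted partner, which does not dimerise, outcompetes dimer formation, any dimer or crotyl end is still a reactive disubstituted alkene that is drawn on to product, and the trisubstituted product is too hindered to re-enter the cycle. Double-bond migration by ruthenium hydrides is held back by 1,4-benzoquinone and the low temperature, and the four acetates keep O7 and O2' from binding ruthenium or adding to the new alkenes.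

Step 12
Reactants: 16 3,8-diprenyl-5,7,2',4'-tetraacetoxyflavone
Product: 17 Kuwanon C (3,8-diprenyl-5,7,2',4'-tetrahydroxyflavone)
Conditions: K2CO3 (4 equiv), MeOH, 0 °C → rt, argon, dark; AcOH to pH 6
Reagents that add atoms: none
Why: Base-mediated transesterification (methanolysis) of aryl acetates; methoxide attacks the activated acetyl carbonyls far faster than the chromenone, and since only acetic acid is used for neutralisation, neither O7 nor O2' should add to the prenyl alkenes.

Compound list
1 | 2,4,6-trihydroxyacetophenone | CC(=O)c1c(O)cc(O)cc1O | starting material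
2 | 1-[2,4-bis(benzyloxy)-6-hydroxyphenyl]ethanone | CC(=O)c1c(O)cc(OCc2ccccc2)cc1OCc1ccccc1 | intermediate
3 | allyl bromide | C=CCBr | starting material
4 | 1-[2-(allyloxy)-4,6-bis(benzyloxy)phenyl]ethanone | CC(=O)c1c(OCC=C)cc(OCc2ccccc2)cc1OCc1ccccc1 | intermediate
5 | 1-[3-allyl-4,6-bis(benzyloxy)-2-hydroxyphenyl]ethanone | CC(=O)c1c(O)c(CC=C)c(OCc2ccccc2)cc1OCc1ccccc1 | intermediate
6 | 2,4-dihydroxybenzoic acid | O=C(O)c1ccc(O)cc1O | starting material
7 | benzyl 2,4-bis(benzyloxy)benzoate | O=C(OCc1ccccc1)c1ccc(OCc2ccccc2)cc1OCc1ccccc1 | intermediate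
8 | 2,4-bis(benzyloxy)benzoic acid | O=C(O)c1ccc(OCc2ccccc2)cc1OCc1ccccc1 | intermediate
9 | 2-acetyl-6-allyl-3,5-bis(benzyloxy)phenyl 2,4-bis(benzyloxy)benzoate | CC(=O)c1c(OC(=O)c2ccc(OCc3ccccc3)cc2OCc2ccccc2)c(CC=C)c(OCc2ccccc2)cc1OCc1ccccc1 | intermediate
10 | 1-[3-allyl-4,6-bis(benzyloxy)-2-hydroxyphenyl]-3-[2,4-bis(benzyloxy)phenyl]propane-1,3-dione | O=C(CC(=O)c1ccc(OCc2ccccc2)cc1OCc1ccccc1)c1c(O)c(CC=C)c(OCc2ccccc2)cc1OCc1ccccc1 | intermediate
11 | (±)-2-allyl-1-[3-allyl-4,6-bis(benzyloxy)-2-hydroxyphenyl]-3-[2,4-bis(benzyloxy)phenyl]propane-1,3-dione (racemic, labile centre) | O=C(C(CC=C)C(=O)c1ccc(OCc2ccccc2)cc1OCc1ccccc1)c1c(O)c(CC=C)c(OCc2ccccc2)cc1OCc1ccccc1 | intermediate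
12 | 3,8-diallyl-5,7-bis(benzyloxy)-2-[2,4-bis(benzyloxy)phenyl]-4H-chromen-4-one | C=CCc1c(-c2ccc(OCc3ccccc3)cc2OCc2ccccc2)oc2c(CC=C)c(OCc3ccccc3)cc(OCc3ccccc3)c2c1=O | intermediate
13 | 3,8-diallyl-5,7,2',4'-tetrahydroxyflavone | C=CCc1c(-c2ccc(O)cc2O)oc2c(CC=C)c(O)cc(O)c2c1=O | intermediate
14 | 3,8-diallyl-5,7,2',4'-tetraacetoxyflavone | C=CCc1c(-c2ccc(OC(C)=O)cc2OC(C)=O)oc2c(CC=C)c(OC(C)=O)cc(OC(C)=O)c2c1=O | intermediate
15 | 2-methyl-2-butene | CC=C(C)C | starting material
16 | 3,8-diprenyl-5,7,2',4'-tetraacetoxyflavone | CC(C)=CCc1c(-c2ccc(OC(C)=O)cc2OC(C)=O)oc2c(CC=C(C)C)c(OC(C)=O)cc(OC(C)=O)c2c1=O | intermediate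
17 | Kuwanon C | CC(C)=CCc1c(-c2ccc(O)cc2O)oc2c(CC=C(C)C)c(O)cc(O)c2c1=O | target

Total step count: 12.
Longest linear sequence: 11 steps (steps 1–3 and 5–12, from 1). Step 4 is the side branch.

Steps most likely to fail

Step 7. O-allylation at the phenol or at the enol oxygen, or a second alkylation at carbon, may compete with the single C-allylation. The fallback sets out from 4 and comes back at 11. It puts the future 3-allyl group on the ketone before any phenol or diketone exists.
- The methyl ketone of 4 is deprotonated with LiN(i-Pr)2 in THF at −78 °C and alkylated with 3, giving 1-[2-(allyloxy)-4,6-bis(benzyloxy)phenyl]pent-4-en-1-one F1.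
- Claisen rearrangement in PhNEt2 at 200 °C should give 1-[3-allyl-4,6-bis(benzyloxy)-2-hydroxyphenyl]pent-4-en-1-one F2.
- Esterification with 8 (EDCI, DMAP, CH2Cl2) gives 6-allyl-3,5-bis(benzyloxy)-2-(pent-4-enoyl)phenyl 2,4-bis(benzyloxy)benzoate F3.
- Baker–Venkataraman rearrangement of its substituted enolate with LiN(SiMe3)2 in THF, as known for propiophenone esters on the way to 3-alkylflavones, delivers 11.

Step 11. The exchange may stall after one chain, ethylidene may be transferred in place of isopropylidene, or the double bonds may migrate into conjugation with ring A or ring C. The fallback sets out from 13 and comes back at 17. It builds the trisubstituted alkenes by olefination of carbonyl groups under non-acidic conditions.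
- Silylation of 13 with TBSOTf and 2,6-lutidine in CH2Cl2 gives 3,8-diallyl-5,7,2',4'-tetrakis(tert-butyldimethylsilyloxy)flavone F4.
- Oxidative cleavage of both alkenes (OsO4 cat., NaIO4, 2,6-lutidine, dioxane/H2O) gives 2,2'-{2-[2,4-bis(tert-butyldimethylsilyloxy)phenyl]-5,7-bis(tert-butyldimethylsilyloxy)-4-oxo-4H-chromene-3,8-diyl}diacetaldehyde F5.
- A twofold Wittig reaction with Ph3P=CMe2 (from isopropyltriphenylphosphonium iodide and n-BuLi, THF, −78 °C) gives 3,8-diprenyl-5,7,2',4'-tetrakis(tert-butyldimethylsilyloxy)flavone F6.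
- Bu4NF buffered with AcOH in THF at 0 °C frees 17.

Step 8. Ring closure of the hindered, hardly enolised 2-allyl diketone may be slow. That leaves room for retro-Claisen cleavage, or for acid loss of the O5 benzyl group before closure, which would blur the 8- versus 6-allyl outcome. The fallback sets out from 10 and comes back at 12. It closes ring C first and forms the C3–allyl bond afterwards by cross-coupling.
- The fully enolised 10 is cyclodehydrated (p-TsOH, toluene, 110 °C) to 8-allyl-5,7-bis(benzyloxy)-2-[2,4-bis(benzyloxy)phenyl]-4H-chromen-4-one F7.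
- C3 is lithiated with LiN(i-Pr)2 in THF at −78 °C and quenched with I2, giving 8-allyl-5,7-bis(benzyloxy)-2-[2,4-bis(benzyloxy)phenyl]-3-iodo-4H-chromen-4-one F8.
- Stille coupling with allyltributylstannane (Pd(PPh3)4, DMF, 80 °C) gives 12.

Further compounds
F1 | step 7 | 1-[2-(allyloxy)-4,6-bis(benzyloxy)phenyl]pent-4-en-1-one | C=CCCC(=O)c1c(OCC=C)cc(OCc2ccccc2)cc1OCc1ccccc1
F2 | step 7 | 1-[3-allyl-4,6-bis(benzyloxy)-2-hydroxyphenyl]pent-4-en-1-one | C=CCCC(=O)c1c(O)c(CC=C)c(OCc2ccccc2)cc1OCc1ccccc1
F3 | step 7 | 6-allyl-3,5-bis(benzyloxy)-2-(pent-4-enoyl)phenyl 2,4-bis(benzyloxy)benzoate | C=CCCC(=O)c1c(OC(=O)c2ccc(OCc3ccccc3)cc2OCc2ccccc2)c(CC=C)c(OCc2ccccc2)cc1OCc1ccccc1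
F4 | step 11 | 3,8-diallyl-5,7,2',4'-tetrakis(tert-butyldimethylsilyloxy)flavone | C=CCc1c(-c2ccc(O[Si](C)(C)C(C)(C)C)cc2O[Si](C)(C)C(C)(C)C)oc2c(CC=C)c(O[Si](C)(C)C(C)(C)C)cc(O[Si](C)(C)C(C)(C)C)c2c1=O
F5 | step 11 | 2,2'-{2-[2,4-bis(tert-butyldimethylsilyloxy)phenyl]-5,7-bis(tert-butyldimethylsilyloxy)-4-oxo-4H-chromene-3,8-diyl}diacetaldehyde | O=CCc1c(-c2ccc(O[Si](C)(C)C(C)(C)C)cc2O[Si](C)(C)C(C)(C)C)oc2c(CC=O)c(O[Si](C)(C)C(C)(C)C)cc(O[Si](C)(C)C(C)(C)C)c2c1=O
F6 | step 11 | 3,8-diprenyl-5,7,2',4'-tetrakis(tert-butyldimethylsilyloxy)flavone | CC(C)=CCc1c(-c2ccc(O[Si](C)(C)C(C)(C)C)cc2O[Si](C)(C)C(C)(C)C)oc2c(CC=C(C)C)c(O[Si](C)(C)C(C)(C)C)cc(O[Si](C)(C)C(C)(C)C)c2c1=O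
F7 | step 8 | 8-allyl-5,7-bis(benzyloxy)-2-[2,4-bis(benzyloxy)phenyl]-4H-chromen-4-one | C=CCc1c(OCc2ccccc2)cc(OCc2ccccc2)c2c(=O)cc(-c3ccc(OCc4ccccc4)cc3OCc3ccccc3)oc12
F8 | step 8 | 8-allyl-5,7-bis(benzyloxy)-2-[2,4-bis(benzyloxy)phenyl]-3-iodo-4H-chromen-4-one | C=CCc1c(OCc2ccccc2)cc(OCc2ccccc2)c2c(=O)c(I)c(-c3ccc(OCc4ccccc4)cc3OCc3ccccc3)oc12
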